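**Numbering used throughout.** Atoms are written C1–C11 (longipinane numbering: C1(=O)–C2=C3(CH3)–C4–C5–C6(CH3)2–C7–C8–C9–C10(CH3)–C11, with the further bonds C11–C1, C4–C10 and C5–C11). Compounds are written as plain numbers 1–30. Open-chain compounds carry their own IUPAC locants in their names.

## Analysis of the target

The target is a longipinane sesquiterpenoid diester. Ring A is the cyclobutane C4–C5–C11–C10, ring B the cyclohexenone C1–C2–C3–C4–C10–C11, and ring C the cycloheptane C5–C6–C7–C8–C9–C10–C11. Ring A is bridged on both diagonals from opposite faces: C4/C11 by the enone unit C3=C2–C1(=O) (a bicyclo[3.1.1]heptenone) and C5/C10 by C6–C7–C8–C9 (a bicyclo[4.1.1]octane); no ring A carbon carries a heteroatom and C10 is quaternary. The six core stereocentres are 4R,5S,7R,9R,10R,11R: C4, C5, C10 and C11 are locked to each other by the two bridges (C10 methyl syn to the enone bridge), while the C7 and C9 oxygens are trans on ring C, the C9 oxygen expected axial on the C11 side and the C7 oxygen equatorial on the C4 side. C9 carries a (Z)-2-methylbut-2-enoate (angelate) and C7 a (2S,3R)-2,3-dimethyloxirane-2-carboxylate whose two methyl groups are cis, as the SMILES encodes; both alcohols are secondary, flanked by a quaternary carbon, and must still be told apart. Sensitive points are the Z-enoate (Z to E isomerization with acid, nucleophiles, radicals, metal hydrides), the epoxide, the strained cyclobutane next to the enone (cationic 1,2-shifts; retro-aldol opening once an oxygen sits on C5 while C1 is a ketone) and the beta-oxygenated C7/C9 array (retro-aldol, beta-elimination). The hard part is the doubly bridged four-membered ring with its quaternary C10, spanned by a 1,3-dioxygenated, gem-dimethyl ring C. The structure invites one move: read as a chain, C5–C4–C3(CH3)–C2–C1–C11=C10(CH3)–C9–C8–C7–C6(CH3)2 is an intact head-to-tail farnesane, the ring A bonds C5–C11 and C4–C10 join its C5=C4 terminus to the C11=C10 trisubstituted alkene, and C5 can be the carbonyl carbon of a ketene and afterwards the electrophile on which ring C closes.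

## Retrosynthetic reasoning

**Ester bonds (30 ⇒ 27 + 28; 27 ⇒ 21 + 25).** The two acyl–oxygen bonds are cut first, because the angelate tolerates neither the reductive nor the radical steps and the epoxide tolerates no acid. Forward, the equatorial C7 hydroxyl of diol 21 has to be acylated by epoxy acid 25 before the axial C9 hydroxyl, and the C9 hydroxyl of 27 is then acylated by angelic acid 28 without Z to E isomerization.

**C7–H bond (21 ⇒ 20).** The C7 carbinol is traced back to a ketone. The free C9 hydroxyl of 20 can deliver hydride across ring C to the same face, which gives the 7,9-trans diol; C7 is a ketone anyway because of the way ring C is closed.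

**C1 oxygen and C9 protecting group (20 ⇒ 19 ⇒ 18).** The C1 carbonyl comes from allylic oxidation of the C2=C3 alkene of 18. It is introduced only after C5 is free of oxygen, because a C5 alkoxide next to a C1 ketone would open ring A by retro-aldol cleavage of C5–C11.

**Ring C, bond C5–C6 (18 ⇒ 17 ⇒ 14).** C5–C6 joins the former ketene carbon to a fully substituted carbon alpha to the C7 carbonyl; this is an aldol retron as long as C5 still bears oxygen. The cut is made here because the chain on C10 already sits on the only face from which it can reach C5, so the C5 configuration cannot go wrong, and the C7/C9 oxygen pattern is then itself the result of an earlier aldol. The price is one C–O bond at C5, removed through oxalate 17. The enolate must form at C6 and not at C8 (beta-elimination of the C9 silyloxy group), so it is generated reductively from the alpha-benzoyloxy ketone of 14.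

**Rings A and B, bonds C5–C11 and C4–C10 (14 ⇒ 13 ⇒ 10 via 12).** Both bonds are cut at once; this opens rings A and B and leaves the open-chain acid 10. Forward, vinylketene 12 must add across its own 6,7-alkene in the crossed sense and set C4, C10 and C11 relative to the one stereocentre in the chain, C9.

**Chain, bond C8–C9 (10 ⇒ 9 ⇒ 8 ⇒ 5 + 2).** The beta-hydroxy ketone is an aldol between enal 5 and the methyl ketone 2; this single step brings in C6–C8 with the latent C6 enolate and sets C9. Enal 5 comes from allylic oxidation of ester 3, and ketone 2 from hydroxy ketone 1.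

**Epoxy acid (25 ⇒ 24 ⇒ 23 ⇒ 22).** The oxirane is set by asymmetric epoxidation of the (E)-allylic alcohol 23, obtained from ester 22, and the primary alcohol of 24 is oxidized to the acid.

## Alternatives that were turned down

**Alternative 1:** the textbook cut, only C5–C11 of ring A. Forward key step: 4-exo-tet alkylation of the C11 enolate of the cis-fused bicyclo[5.4.0]undecenone keto tosylate A1. Turned down because C5 is a secondary carbon next to the gem-dimethyl carbon C6, so the displacement is neopentylic and elimination or fragmentation should win. In addition, A1 already holds five stereocentres, among them the quaternary C10, and would need a long annulation sequence before the hardest ring is even attempted.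

**Alternative 2:** cut C4–C10 and C5–C11 but keep both tethers, which leads to the eleven-membered humulane-type trienone A2. Forward key step: transannular enone–alkene [2+2] photocycloaddition (or its cationic, biomimetic variant). Turned down because an excited enone with a three-atom tether closes the five-membered ring first and gives the fused bicyclo[3.2.0] isomer (bonds C11–C4 and C10–C5), and a cross-conjugated trienone has competing E/Z and electrocyclic channels. The cationic variant ends in a cyclobutylcarbinyl cation that ring-expands. The macrocycle with three defined alkenes and two stereocentres costs more steps than the key step would save.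

**Alternative 3:** skeleton first: longipin-2-en-1-one A3, then C–H oxidation at C7 and C9. Turned down because C7–H2 and C9–H2 are unactivated methylenes shielded by quaternary neighbours, C8–H2 is the more exposed site, and the C3 methyl group is the more reactive allylic one. The C1 carbonyl points away from ring C and cannot direct, and the trans arrangement and the differentiation of the two oxygens would remain unsolved.

Key step: step 6

**Assumption 1:** (−)-Ipc2BCl is taken to deliver enolate 6 to the Re face of the aldehyde of 5 (8R carbinol); if the sense is the opposite one, (+)-Ipc2BCl is used and nothing else changes.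
**Assumption 2:** the oxirane of the target is taken as encoded, (2S,3R) with cis methyl groups.

## Route

Step 1
Reactants: 1 3-hydroxy-3-methylbutan-2-one
Product: 2 2-methyl-3-oxobutan-2-yl benzoate
Conditions: BzCl, pyridine, DMAP (cat.), CH2Cl2, 40 °C
Reagents that add atoms: benzoyl chloride, O=C(Cl)c1ccccc1
Why: Nucleophile-catalysed acylation of a tertiary alcohol; the benzoate survives soft enolization and is later the leaving group alpha to the ketone.

Step 2
Reactants: 3 methyl (2E)-3,7-dimethylocta-2,6-dienoate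
Product: 5 methyl (2E,6E)-3,7-dimethyl-8-oxoocta-2,6-dienoate, via hydroxy ester 4 (not isolated)
Conditions: SeO2 (cat.), tBuOOH, salicylic acid (cat.), CH2Cl2, rt; filtration; then MnO2, CH2Cl2, rt
Reagents that add atoms: tert-butyl hydroperoxide, CC(C)(C)OO; selenium dioxide, O=[Se]=O
Why: Riley allylic oxidation (ene reaction, then [2,3]-shift) attacks the (E)-methyl group of the electron-rich 6,7-alkene, the conjugated 2,3-alkene being deactivated; MnO2 takes the allylic alcohol on to the enal.

Step 3
Reactants: 2 2-methyl-3-oxobutan-2-yl benzoate; 5 methyl (2E,6E)-3,7-dimethyl-8-oxoocta-2,6-dienoate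
Product: 8 methyl (2E,6E,8R)-11-(benzoyloxy)-8-hydroxy-3,7,11-trimethyl-10-oxododeca-2,6-dienoate, via boron enolate 6 (not isolated), via boron aldolate 7 (not isolated)
Conditions: 2, (−)-Ipc2BCl, Et3N, Et2O, 0 °C; then 5, −78 to −20 °C; then H2O2, MeOH, pH 7 buffer, 0 °C
Reagents that add atoms: none
Why: Paterson boron aldol of a methyl ketone; 2 can enolize only at its methyl group, and alpha'-benzoyloxy ketones are established substrates for soft boron enolization. The chiral boron ligands should steer the enolate to the Re face of the enal and set the carbinol (C9 of the skeleton) as 8R.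

Step 4
Reactants: 8 methyl (2E,6E,8R)-11-(benzoyloxy)-8-hydroxy-3,7,11-trimethyl-10-oxododeca-2,6-dienoate
Product: 9 methyl (2E,6E,8R)-11-(benzoyloxy)-8-[(tert-butyldimethylsilyl)oxy]-3,7,11-trimethyl-10-oxododeca-2,6-dienoate
Conditions: TBSOTf, 2,6-lutidine, CH2Cl2, −78 °C
Reagents that add atoms: tert-butyldimethylsilyl trifluoromethanesulfonate, CC(C)(C)[Si](C)(C)OS(=O)(=O)C(F)(F)F
Why: Silylation of a beta-hydroxy ketone under non-eliminating conditions; the silyl ether is a poor leaving group in the base-mediated key step and is the steric element at C9.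

Step 5
Reactants: 9 methyl (2E,6E,8R)-11-(benzoyloxy)-8-[(tert-butyldimethylsilyl)oxy]-3,7,11-trimethyl-10-oxododeca-2,6-dienoate
Product: 10 (2E,6E,8R)-11-(benzoyloxy)-8-[(tert-butyldimethylsilyl)oxy]-3,7,11-trimethyl-10-oxododeca-2,6-dienoic acid
Conditions: Me3SnOH, ClCH2CH2Cl, 80 °C; then 0.1 M aq. HCl wash
Reagents that add atoms: trimethyltin hydroxide, C[Sn](C)(C)O
Why: Near-neutral methyl ester cleavage with Me3SnOH, which should spare the hindered tertiary benzoate and the beta-silyloxy ketone that aqueous hydroxide would attack.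

Step 6
Reactants: 10 (2E,6E,8R)-11-(benzoyloxy)-8-[(tert-butyldimethylsilyl)oxy]-3,7,11-trimethyl-10-oxododeca-2,6-dienoic acid
Product: 13 (1R,5S,7S)-7-[(1R)-4-(benzoyloxy)-1-[(tert-butyldimethylsilyl)oxy]-4-methyl-3-oxopentyl]-7-methyl-2-methylidenebicyclo[3.1.1]heptan-6-one, via acid chloride 11 (not isolated), via vinylketene 12 (not isolated)
Conditions: 1-chloro-N,N,2-trimethylprop-1-en-1-amine, CH2Cl2, 0 °C to rt; then slow addition to Et3N, toluene, 110 °C (high dilution)
Reagents that add atoms: none
Why: Acid chloride 11 loses HCl by 1,4-elimination through the C3 methyl group and gives the cross-conjugated vinylketene 12, kept dilute by slow addition. The ketene carbon C5 bonds to C11, the less substituted carbon of the (6E)-alkene, and the ketene alpha-carbon C4 closes on C10, which best carries the positive charge of the asynchronous thermal [2+2] transition state; this is the crossed mode, and the closest known reaction type is the intramolecular vinylketene–alkene cycloaddition of 3-methyl-2-enoyl chlorides of the geranic and farnesic series to 2-methylidenebicyclo[3.1.1]heptan-6-ones. Ring A closes as the four-membered ring of the cycloadduct (bonds C5–C11 and C4–C10), and ring B as the six-membered ring that the three-atom tether C3–C2–C1 completes in the same event. C4 and C11 can only be cis because they are the bridgeheads; C10 follows from the alkene geometry by suprafacial addition, the methyl group cis to the tether ending syn to the C1–C3 bridge and the C9 branch anti, as ring C requires. The absolute sense is relayed from C9: in the arrangement expected to be favoured the C9–H bond lies over the forming four-membered ring, the C9–C8 bond is anti to the forming C4–C10 bond as the better donor and the silyloxy group points outward, which leads to the 1R,5S,7S ketone. The step needs regioselectivity for the crossed adduct, secured by the disubstituted distal alkene carbon, and survival of the beta-silyloxy ketone, which Et3N should not enolize at a useful rate.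

Step 7
Reactants: 13 (1R,5S,7S)-7-[(1R)-4-(benzoyloxy)-1-[(tert-butyldimethylsilyl)oxy]-4-methyl-3-oxopentyl]-7-methyl-2-methylidenebicyclo[3.1.1]heptan-6-one
Product: 14 (1R,5S,7S)-7-[(1R)-4-(benzoyloxy)-1-[(tert-butyldimethylsilyl)oxy]-4-methyl-3-oxopentyl]-2,7-dimethylbicyclo[3.1.1]hept-2-en-6-one
Conditions: PdCl2(MeCN)2 (cat.), benzene, 60 °C
Reagents that add atoms: none
Why: Palladium-catalysed isomerization of the exocyclic alkene into the more stable trisubstituted ring alkene (C2=C3), as in the pinene series; it is done before any radical step so that no cyclobutylcarbinyl radical can arise by addition to the methylidene group.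

Step 8
Reactants: 14 (1R,5S,7S)-7-[(1R)-4-(benzoyloxy)-1-[(tert-butyldimethylsilyl)oxy]-4-methyl-3-oxopentyl]-2,7-dimethylbicyclo[3.1.1]hept-2-en-6-one
Product: 17 methyl (4R,5S,9R,10S,11S)-9-[(tert-butyldimethylsilyl)oxy]-7-oxolongipin-2-en-5-yl oxalate, via samarium enolate 15 (not isolated), via samarium aldolate 16 (not isolated)
Conditions: SmI2 (2.2 equiv), THF, −78 °C; then ClC(O)CO2Me, DMAP, −78 to 0 °C
Reagents that add atoms: methyl chlorooxoacetate, COC(=O)C(=O)Cl
Why: SmI2 cleaves the C–O bond alpha to the ketone and gives the fully substituted samarium enolate 15 at C6 only, so no enolate toward C8 and no beta-elimination at C9 can occur. Reformatsky-type intramolecular aldol addition to the strained cyclobutanone closes ring C; the chain reaches C5 only from the face anti to the C1–C3 bridge, which fixes the C5–C6 bond, and the tertiary aldolate 16 is acylated before it can revert.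

Step 9
Reactants: 17 methyl (4R,5S,9R,10S,11S)-9-[(tert-butyldimethylsilyl)oxy]-7-oxolongipin-2-en-5-yl oxalate
Product: 18 (4R,5R,9R,10S,11R)-9-[(tert-butyldimethylsilyl)oxy]longipin-2-en-7-one
Conditions: Bu3SnH (excess, 0.5 M), AIBN (cat.), toluene, 100 °C
Reagents that add atoms: none
Why: Barton–McCombie-type deoxygenation of a tertiary methyl oxalate. The C5 radical cannot invert because C6 is tied into ring C, so hydrogen arrives on the face of the C1–C3 bridge and C5 keeps the arrangement of the target; the high tin hydride concentration is meant to outrun a 1,2-acyl shift.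

Step 10
Reactants: 18 (4R,5R,9R,10S,11R)-9-[(tert-butyldimethylsilyl)oxy]longipin-2-en-7-one
Product: 19 (4R,5S,9R,10R,11R)-9-[(tert-butyldimethylsilyl)oxy]longipin-2-ene-1,7-dione
Conditions: Rh2(cap)4 (cap = caprolactamate, cat.), tBuOOH, CH2Cl2, rt
Reagents that add atoms: tert-butyl hydroperoxide, CC(C)(C)OO
Why: Allylic C–H oxidation of a cyclic trisubstituted alkene to the enone; C1 is the only secondary allylic position (C4 is a bridgehead), as in the oxidation of pinene-type alkenes to verbenone-type enones.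

Step 11
Reactants: 19 (4R,5S,9R,10R,11R)-9-[(tert-butyldimethylsilyl)oxy]longipin-2-ene-1,7-dione
Product: 20 (4R,5S,9R,10R,11R)-9-hydroxylongipin-2-ene-1,7-dione
Conditions: HF·pyridine, pyridine, THF, 0 °C to rt
Reagents that add atoms: none
Why: Buffered acidic desilylation, under which the beta-hydroxy ketone should neither eliminate nor undergo retro-aldol opening of ring C.

Step 12
Reactants: 20 (4R,5S,9R,10R,11R)-9-hydroxylongipin-2-ene-1,7-dione
Product: 21 (4R,5S,7R,9R,10R,11R)-7,9-dihydroxylongipin-2-en-1-one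
Conditions: Me4NBH(OAc)3, MeCN/AcOH, −30 °C
Reagents that add atoms: none
Why: Evans–Saksena reduction: the acetoxyborohydride bound to the axial C9 oxygen delivers hydride intramolecularly to the same face of the C7 ketone, which sets C7 (7R) trans to the C9 oxygen. The reagent does not reduce the enone.

Step 13
Reactants: 22 ethyl (2E)-2-methylbut-2-enoate
Product: 23 (2E)-2-methylbut-2-en-1-ol
Conditions: iBu2AlH, CH2Cl2, −78 °C; Rochelle salt work-up
Reagents that add atoms: none
Why: 1,2-Reduction of the conjugated ester to the allylic alcohol with retention of the E geometry.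

Step 14
Reactants: 23 (2E)-2-methylbut-2-en-1-ol
Product: 24 [(2R,3R)-2,3-dimethyloxiran-2-yl]methanol
Conditions: Ti(OiPr)4 (cat.), D-(−)-diethyl tartrate (cat.), tBuOOH, 4 Å MS, CH2Cl2, −20 °C
Reagents that add atoms: tert-butyl hydroperoxide, CC(C)(C)OO
Why: Sharpless asymmetric epoxidation of an (E)-trisubstituted allylic alcohol, a favourable substrate class; the D-tartrate is the antipode of the one that gives (2S)-epoxy alcohols, and the cis methyl groups follow from the E-alkene.

Step 15
Reactants: 24 [(2R,3R)-2,3-dimethyloxiran-2-yl]methanol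
Product: 25 (2S,3R)-2,3-dimethyloxirane-2-carboxylic acid
Conditions: RuCl3·xH2O (cat.), NaIO4, CCl4/MeCN/H2O, rt
Reagents that add atoms: sodium periodate, [Na+].[O-]I(=O)(=O)=O; water, O
Why: Ruthenium tetroxide oxidation of an epoxy alcohol to the glycidic acid; the quaternary alpha-carbon cannot epimerize (the descriptor changes from 2R to 2S only through the priority rules).

Step 16
Reactants: 21 (4R,5S,7R,9R,10R,11R)-7,9-dihydroxylongipin-2-en-1-one; 25 (2S,3R)-2,3-dimethyloxirane-2-carboxylic acid
Product: 27 (4R,5S,7R,9R,10R,11R)-9-hydroxy-1-oxolongipin-2-en-7-yl (2S,3R)-2,3-dimethyloxirane-2-carboxylate, via mixed anhydride 26 (not isolated)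
Conditions: 25, 2,4,6-trichlorobenzoyl chloride, Et3N, THF, 0 °C; then 21 (slight excess), DMAP, toluene, 0 °C to rt
Reagents that add atoms: none
Why: Yamaguchi esterification. The equatorial C7 hydroxyl should react before the axial C9 hydroxyl, which is gauche to the C10 methyl group and to C11; coupling with enantiopure 25 also turns any minor enantiomer carried from step 3 into a separable diastereomer.

Step 17
Reactants: 27 (4R,5S,7R,9R,10R,11R)-9-hydroxy-1-oxolongipin-2-en-7-yl (2S,3R)-2,3-dimethyloxirane-2-carboxylate; 28 (2Z)-2-methylbut-2-enoic acid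
Product: 30 (4R,5S,7R,9R,10R,11R)-9-{[(2Z)-2-methylbut-2-enoyl]oxy}-1-oxolongipin-2-en-7-yl (2S,3R)-2,3-dimethyloxirane-2-carboxylate, via mixed anhydride 29 (not isolated)
Conditions: 28, 2,4,6-trichlorobenzoyl chloride, Et3N, toluene, rt; then 27, toluene, 75 °C (no nucleophilic catalyst)
Reagents that add atoms: none
Why: Mixed-anhydride acylation of the remaining C9 hydroxyl; without a nucleophilic catalyst the Z-enoate should not isomerize to the E ester, and the step comes last so that the angelate meets no reductant, radical or metal hydride.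

## Compound list

1 | 3-hydroxy-3-methylbutan-2-one | CC(=O)C(C)(C)O | starting material
2 | 2-methyl-3-oxobutan-2-yl benzoate | CC(=O)C(C)(C)OC(=O)c1ccccc1 | intermediate
3 | methyl (2E)-3,7-dimethylocta-2,6-dienoate (methyl geranate) | COC(=O)/C=C(\C)CCC=C(C)C | starting material
4 | methyl (2E,6E)-8-hydroxy-3,7-dimethylocta-2,6-dienoate | COC(=O)/C=C(\C)CC/C=C(\C)CO | intermediate
5 | methyl (2E,6E)-3,7-dimethyl-8-oxoocta-2,6-dienoate | COC(=O)/C=C(\C)CC/C=C(\C)C=O | intermediate
6 | 3-{[bis(isopinocampheyl)boranyl]oxy}-2-methylbut-3-en-2-yl benzoate (boron enolate of 2) | C=C(OB([C@@H]1C[C@@H]2C[C@H]([C@H]1C)C2(C)C)[C@@H]1C[C@@H]2C[C@H]([C@H]1C)C2(C)C)C(C)(C)OC(=O)c1ccccc1 | intermediate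
7 | O-[bis(isopinocampheyl)boranyl] derivative of 8 (boron aldolate) | COC(=O)/C=C(\C)CC/C=C(\C)[C@H](OB([C@@H]1C[C@@H]2C[C@H]([C@H]1C)C2(C)C)[C@@H]1C[C@@H]2C[C@H]([C@H]1C)C2(C)C)CC(=O)C(C)(C)OC(=O)c1ccccc1 | intermediate
8 | methyl (2E,6E,8R)-11-(benzoyloxy)-8-hydroxy-3,7,11-trimethyl-10-oxododeca-2,6-dienoate | COC(=O)/C=C(\C)CC/C=C(\C)[C@H](O)CC(=O)C(C)(C)OC(=O)c1ccccc1 | intermediate
9 | methyl (2E,6E,8R)-11-(benzoyloxy)-8-[(tert-butyldimethylsilyl)oxy]-3,7,11-trimethyl-10-oxododeca-2,6-dienoate | COC(=O)/C=C(\C)CC/C=C(\C)[C@H](O[Si](C)(C)C(C)(C)C)CC(=O)C(C)(C)OC(=O)c1ccccc1 | intermediate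
10 | (2E,6E,8R)-11-(benzoyloxy)-8-[(tert-butyldimethylsilyl)oxy]-3,7,11-trimethyl-10-oxododeca-2,6-dienoic acid | OC(=O)/C=C(\C)CC/C=C(\C)[C@H](O[Si](C)(C)C(C)(C)C)CC(=O)C(C)(C)OC(=O)c1ccccc1 | intermediate
11 | (2E,6E,8R)-11-(benzoyloxy)-8-[(tert-butyldimethylsilyl)oxy]-3,7,11-trimethyl-10-oxododeca-2,6-dienoyl chloride | ClC(=O)/C=C(\C)CC/C=C(\C)[C@H](O[Si](C)(C)C(C)(C)C)CC(=O)C(C)(C)OC(=O)c1ccccc1 | intermediate
12 | (6E,8R)-11-(benzoyloxy)-8-[(tert-butyldimethylsilyl)oxy]-7,11-dimethyl-3-methylidene-10-oxododeca-1,6-dien-1-one (vinylketene) | O=C=CC(=C)CC/C=C(\C)[C@H](O[Si](C)(C)C(C)(C)C)CC(=O)C(C)(C)OC(=O)c1ccccc1 | intermediate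
13 | (1R,5S,7S)-7-[(1R)-4-(benzoyloxy)-1-[(tert-butyldimethylsilyl)oxy]-4-methyl-3-oxopentyl]-7-methyl-2-methylidenebicyclo[3.1.1]heptan-6-one | CC(C)(OC(=O)c1ccccc1)C(=O)C[C@@H](O[Si](C)(C)C(C)(C)C)[C@@]1(C)[C@@H]2CCC(=C)[C@H]1C2=O | intermediate
14 | (1R,5S,7S)-7-[(1R)-4-(benzoyloxy)-1-[(tert-butyldimethylsilyl)oxy]-4-methyl-3-oxopentyl]-2,7-dimethylbicyclo[3.1.1]hept-2-en-6-one | CC(C)(OC(=O)c1ccccc1)C(=O)C[C@@H](O[Si](C)(C)C(C)(C)C)[C@@]1(C)[C@@H]2CC=C(C)[C@H]1C2=O | intermediate
15 | diiodosamarium enolate formed from 14 by loss of benzoate (C7–O–SmI2, C6=C7) | CC(C)=C(O[Sm](I)I)C[C@@H](O[Si](C)(C)C(C)(C)C)[C@@]1(C)[C@@H]2CC=C(C)[C@H]1C2=O | intermediate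
16 | diiodosamarium alkoxide of (4R,5S,9R,10S,11S)-9-[(tert-butyldimethylsilyl)oxy]-5-hydroxylongipin-2-en-7-one | CC(C)(C)[Si](C)(C)O[C@@H]1CC(=O)C(C)(C)[C@]2(O[Sm](I)I)[C@H]3CC=C(C)[C@@H]2[C@]31C | intermediate
17 | methyl (4R,5S,9R,10S,11S)-9-[(tert-butyldimethylsilyl)oxy]-7-oxolongipin-2-en-5-yl oxalate | CC(C)(C)[Si](C)(C)O[C@@H]1CC(=O)C(C)(C)[C@]2(OC(=O)C(=O)OC)[C@H]3CC=C(C)[C@@H]2[C@]31C | intermediate
18 | (4R,5R,9R,10S,11R)-9-[(tert-butyldimethylsilyl)oxy]longipin-2-en-7-one | CC(C)(C)[Si](C)(C)O[C@@H]1CC(=O)C(C)(C)[C@@H]2[C@H]3CC=C(C)[C@@H]2[C@]31C | intermediate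
19 | (4R,5S,9R,10R,11R)-9-[(tert-butyldimethylsilyl)oxy]longipin-2-ene-1,7-dione | CC(C)(C)[Si](C)(C)O[C@@H]1CC(=O)C(C)(C)[C@@H]2[C@H]3C(=O)C=C(C)[C@@H]2[C@]31C | intermediate
20 | (4R,5S,9R,10R,11R)-9-hydroxylongipin-2-ene-1,7-dione | O[C@@H]1CC(=O)C(C)(C)[C@@H]2[C@H]3C(=O)C=C(C)[C@@H]2[C@]31C | intermediate
21 | (4R,5S,7R,9R,10R,11R)-7,9-dihydroxylongipin-2-en-1-one | O[C@@H]1C[C@@H](O)C(C)(C)[C@@H]2[C@H]3C(=O)C=C(C)[C@@H]2[C@]31C | intermediate
22 | ethyl (2E)-2-methylbut-2-enoate (ethyl tiglate) | C/C=C(\C)C(=O)OCC | starting material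
23 | (2E)-2-methylbut-2-en-1-ol | C/C=C(\C)CO | intermediate
24 | [(2R,3R)-2,3-dimethyloxiran-2-yl]methanol | OC[C@@]1(C)O[C@@H]1C | intermediate
25 | (2S,3R)-2,3-dimethyloxirane-2-carboxylic acid | OC(=O)[C@@]1(C)O[C@@H]1C | intermediate
26 | (2S,3R)-2,3-dimethyloxirane-2-carboxylic 2,4,6-trichlorobenzoic anhydride | O=C(OC(=O)[C@@]1(C)O[C@@H]1C)c1c(Cl)cc(Cl)cc1Cl | intermediate
27 | (4R,5S,7R,9R,10R,11R)-9-hydroxy-1-oxolongipin-2-en-7-yl (2S,3R)-2,3-dimethyloxirane-2-carboxylate | O[C@@H]1C[C@@H](OC(=O)[C@@]2(C)O[C@@H]2C)C(C)(C)[C@@H]2[C@H]3C(=O)C=C(C)[C@@H]2[C@]31C | intermediate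
28 | (2Z)-2-methylbut-2-enoic acid (angelic acid) | C/C=C(/C)C(=O)O | starting material
29 | (2Z)-2-methylbut-2-enoic 2,4,6-trichlorobenzoic anhydride | C/C=C(/C)C(=O)OC(=O)c1c(Cl)cc(Cl)cc1Cl | intermediate
30 | (4R,5S,7R,9R,10R,11R)-9-{[(2Z)-2-methylbut-2-enoyl]oxy}-1-oxolongipin-2-en-7-yl (2S,3R)-2,3-dimethyloxirane-2-carboxylate | C/C=C(/C)C(=O)O[C@@H]1C[C@@H](OC(=O)[C@@]2(C)O[C@@H]2C)C(C)(C)[C@@H]2[C@H]3C(=O)C=C(C)[C@@H]2[C@]31C | target

## Step count and least certain steps

Total: 17 steps. Longest linear sequence: 13 steps (steps 2 to 12, then 16 and 17) from 3.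

**Step 6 (key step).** The most likely failure is poor or reversed facial selectivity: if the rotamer with the silyloxy group over the forming four-membered ring competes, the diastereomer with the enantiomeric bicyclic core would form. Oligomerization of the ketene and slow enolization of the chain ketone with loss of the silyloxy group are further risks. The fallback takes stereocontrol out of the cycloaddition; it sets out from 5 and comes back at 14. The aldehyde of 5 is masked (HC(OMe)3, MeOH, PPTS) as methyl (2E,6E)-8,8-dimethoxy-3,7-dimethylocta-2,6-dienoate F1. Me3SnOH gives (2E,6E)-8,8-dimethoxy-3,7-dimethylocta-2,6-dienoic acid F2, and the same acid chloride/Et3N protocol gives rac-(1R,5S,7S)-7-(dimethoxymethyl)-7-methyl-2-methylidenebicyclo[3.1.1]heptan-6-one F3, where no facial question arises. PdCl2(MeCN)2 isomerizes it to rac-(1R,5S,7S)-7-(dimethoxymethyl)-2,7-dimethylbicyclo[3.1.1]hept-2-en-6-one F4, and PPTS in wet acetone frees rac-(1R,5S,7S)-2,7-dimethyl-6-oxobicyclo[3.1.1]hept-2-ene-7-carbaldehyde F5. Boron enolate 6 then adds under reagent control to both enantiomers of F5, and the two diastereomeric aldols are separated by chromatography. The one with the right core, (1R,5S,7S)-7-[(1R)-4-(benzoyloxy)-1-hydroxy-4-methyl-3-oxopentyl]-2,7-dimethylbicyclo[3.1.1]hept-2-en-6-one F6, is silylated (TBSOTf, 2,6-lutidine) to 14.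

**Step 8.** The samarium enolate may be protonated, or the aldolate may revert before it is acylated, because a seven-membered ring has to close on a hindered carbonyl and the aldol is reversible under basic conditions. The fallback replaces the reversible metal aldolate by a Lewis acid-promoted Mukaiyama aldol; it sets out from 14 and comes back at 17. SmI2 followed by Me3SiCl traps the enolate as (1R,5S,7S)-7-{(1R)-1-[(tert-butyldimethylsilyl)oxy]-4-methyl-3-[(trimethylsilyl)oxy]pent-3-en-1-yl}-2,7-dimethylbicyclo[3.1.1]hept-2-en-6-one F7. TiCl4 in CH2Cl2 at −78 °C closes ring C to (4R,5S,9R,10S,11S)-9-[(tert-butyldimethylsilyl)oxy]-5-hydroxylongipin-2-en-7-one F8, and ClC(O)CO2Me with DMAP and pyridine gives 17.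

**Step 9.** The C5 radical sits beta to the C7 carbonyl; a 1,2-acyl shift (3-exo attack on the carbonyl, then beta-scission) would contract ring C, and the hindered oxalate may fragment slowly. The fallback generates the radical only after C7 has become a carbinol; it sets out from 17 and comes back at 21. HF·pyridine gives methyl (4R,5S,9R,10S,11S)-9-hydroxy-7-oxolongipin-2-en-5-yl oxalate F9, and Me4NBH(OAc)3 gives methyl (4R,5S,7R,9R,10S,11S)-7,9-dihydroxylongipin-2-en-5-yl oxalate F10. Bu3SnH/AIBN gives (4R,5R,7R,9R,10S,11R)-longipin-2-ene-7,9-diol F11, and Et3SiOTf/2,6-lutidine gives (4R,5R,7R,9R,10S,11R)-7,9-bis[(triethylsilyl)oxy]longipin-2-ene F12. Rh2(cap)4/tBuOOH gives (4R,5S,7R,9R,10R,11R)-7,9-bis[(triethylsilyl)oxy]longipin-2-en-1-one F13, and HF·pyridine gives 21.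

**Step 16.** Acylation may occur at the wrong hydroxyl or at both, because the two alcohols differ only in their axial or equatorial position and in their neighbours. The fallback fixes the regiochemistry by an Evans–Tishchenko reduction; it sets out from 20 and comes back at 27. Acetaldehyde with SmI2 (cat.) in THF at −10 °C reduces C7 from the C9 hemiacetal and leaves the acyl group on the C9 oxygen, which gives (4R,5S,7R,9R,10R,11R)-7-hydroxy-1-oxolongipin-2-en-9-yl acetate F14. Yamaguchi coupling with 25 gives (4R,5S,7R,9R,10R,11R)-9-acetoxy-1-oxolongipin-2-en-7-yl (2S,3R)-2,3-dimethyloxirane-2-carboxylate F15. K2CO3 in MeOH at 0 °C should remove the unhindered acetate faster than the alpha-quaternary glycidate and give 27.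

## Further compounds

F1 | step 6 | methyl (2E,6E)-8,8-dimethoxy-3,7-dimethylocta-2,6-dienoate | COC(=O)/C=C(\C)CC/C=C(\C)C(OC)OC
F2 | step 6 | (2E,6E)-8,8-dimethoxy-3,7-dimethylocta-2,6-dienoic acid | OC(=O)/C=C(\C)CC/C=C(\C)C(OC)OC
F3 | step 6 | rac-(1R,5S,7S)-7-(dimethoxymethyl)-7-methyl-2-methylidenebicyclo[3.1.1]heptan-6-one (racemic; the enantiomer that leads on is drawn) | COC(OC)[C@@]1(C)[C@@H]2CCC(=C)[C@H]1C2=O
F4 | step 6 | rac-(1R,5S,7S)-7-(dimethoxymethyl)-2,7-dimethylbicyclo[3.1.1]hept-2-en-6-one (racemic; the enantiomer that leads on is drawn) | COC(OC)[C@@]1(C)[C@@H]2CC=C(C)[C@H]1C2=O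
F5 | step 6 | rac-(1R,5S,7S)-2,7-dimethyl-6-oxobicyclo[3.1.1]hept-2-ene-7-carbaldehyde (racemic; the enantiomer that leads on is drawn) | O=C[C@@]1(C)[C@@H]2CC=C(C)[C@H]1C2=O
F6 | step 6 | (1R,5S,7S)-7-[(1R)-4-(benzoyloxy)-1-hydroxy-4-methyl-3-oxopentyl]-2,7-dimethylbicyclo[3.1.1]hept-2-en-6-one | CC(C)(OC(=O)c1ccccc1)C(=O)C[C@@H](O)[C@@]1(C)[C@@H]2CC=C(C)[C@H]1C2=O
F7 | step 8 | (1R,5S,7S)-7-{(1R)-1-[(tert-butyldimethylsilyl)oxy]-4-methyl-3-[(trimethylsilyl)oxy]pent-3-en-1-yl}-2,7-dimethylbicyclo[3.1.1]hept-2-en-6-one | CC(C)=C(O[Si](C)(C)C)C[C@@H](O[Si](C)(C)C(C)(C)C)[C@@]1(C)[C@@H]2CC=C(C)[C@H]1C2=O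
F8 | step 8 | (4R,5S,9R,10S,11S)-9-[(tert-butyldimethylsilyl)oxy]-5-hydroxylongipin-2-en-7-one | CC(C)(C)[Si](C)(C)O[C@@H]1CC(=O)C(C)(C)[C@]2(O)[C@H]3CC=C(C)[C@@H]2[C@]31C
F9 | step 9 | methyl (4R,5S,9R,10S,11S)-9-hydroxy-7-oxolongipin-2-en-5-yl oxalate | O[C@@H]1CC(=O)C(C)(C)[C@]2(OC(=O)C(=O)OC)[C@H]3CC=C(C)[C@@H]2[C@]31C
F10 | step 9 | methyl (4R,5S,7R,9R,10S,11S)-7,9-dihydroxylongipin-2-en-5-yl oxalate | O[C@@H]1C[C@@H](O)C(C)(C)[C@]2(OC(=O)C(=O)OC)[C@H]3CC=C(C)[C@@H]2[C@]31C
F11 | step 9 | (4R,5R,7R,9R,10S,11R)-longipin-2-ene-7,9-diol | O[C@@H]1C[C@@H](O)C(C)(C)[C@@H]2[C@H]3CC=C(C)[C@@H]2[C@]31C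
F12 | step 9 | (4R,5R,7R,9R,10S,11R)-7,9-bis[(triethylsilyl)oxy]longipin-2-ene | CC[Si](CC)(CC)O[C@@H]1C[C@@H](O[Si](CC)(CC)CC)C(C)(C)[C@@H]2[C@H]3CC=C(C)[C@@H]2[C@]31C
F13 | step 9 | (4R,5S,7R,9R,10R,11R)-7,9-bis[(triethylsilyl)oxy]longipin-2-en-1-one | CC[Si](CC)(CC)O[C@@H]1C[C@@H](O[Si](CC)(CC)CC)C(C)(C)[C@@H]2[C@H]3C(=O)C=C(C)[C@@H]2[C@]31C
F14 | step 16 | (4R,5S,7R,9R,10R,11R)-7-hydroxy-1-oxolongipin-2-en-9-yl acetate | CC(=O)O[C@@H]1C[C@@H](O)C(C)(C)[C@@H]2[C@H]3C(=O)C=C(C)[C@@H]2[C@]31C
F15 | step 16 | (4R,5S,7R,9R,10R,11R)-9-acetoxy-1-oxolongipin-2-en-7-yl (2S,3R)-2,3-dimethyloxirane-2-carboxylate | CC(=O)O[C@@H]1C[C@@H](OC(=O)[C@@]2(C)O[C@@H]2C)C(C)(C)[C@@H]2[C@H]3C(=O)C=C(C)[C@@H]2[C@]31C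
A1 | alternative 1 | cis-fused bicyclo[5.4.0]undecenone keto tosylate: 7,9-bis[(tert-butyldimethylsilyl)oxy]-5-(tosyloxy)-5,11-seco-longipin-2-en-1-one (C5–C11 bond absent, C11 a methylene) | CC(C)(C)[Si](C)(C)O[C@@H]1C[C@@H](O[Si](C)(C)C(C)(C)C)C(C)(C)[C@@H](OS(=O)(=O)c2ccc(C)cc2)[C@@H]2C(C)=CC(=O)C[C@@]21C
A2 | alternative 2 | eleven-membered humulane-type trienone: 7,9-bis[(tert-butyldimethylsilyl)oxy]-3,6,6,10-tetramethylcycloundeca-2,4,10-trien-1-one (skeleton numbering of the target; C4=C5 and C10=C11 E, C2=C3 ring-cis) | CC1=C\C(=O)/C=C(\C)[C@H](O[Si](C)(C)C(C)(C)C)C[C@@H](O[Si](C)(C)C(C)(C)C)C(C)(C)/C=C/1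
A3 | alternative 3 | (4R,5S,10R,11R)-longipin-2-en-1-one | C1CCC(C)(C)[C@@H]2[C@H]3C(=O)C=C(C)[C@@H]2[C@]31C
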